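**Retrosynthetic overview**

- Feature: in the 2,3-dihydro-1-benzofuran core, the O1–C2 bond joins the phenol oxygen O1 to C2, a benzylic carbon whose 4-oxygenated phenyl ring stabilises a cation. C2 can therefore be generated as a cation by loss of CO2 from the carboxyl-bearing α-carbon of an open-chain acid, which is the ring-opened form of a six-membered 3,4-diarylchroman-2-one.
- Disconnections, latest first: the stilbene C–C bond at C5 (Heck reaction of an aryl chloride), then O1–C2 (decarboxylative cation capture by the silylated phenol oxygen), then the α-carbon–aryl bond (palladium enolate arylation), then the C4–aryl bond of the chromanone (rhodium asymmetric 1,4-addition, which sets the one controlling stereocentre, C3 of the target).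
- Ring order: the benzo ring is bought in 6-chlorocoumarin, the six-membered lactone ring is opened in step 2, and the five-membered dihydrofuran ring is closed in step 6. The styryl arm and the free phenols follow.

Key step: step 6

Assumption 1: the (S)-configured bisphosphine is taken to deliver the aryl group to the face of C4 that gives the (S)-lactone, as expected from the behaviour of unsubstituted coumarin; if the first batch shows the opposite sense, the antipodal ligand is used.
Assumption 2: 3,5-diacetoxystyrene, needed only in one fallback, is taken as a purchasable reagent.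
Locants O1, C2, C3, C3a, C5 and C7a refer to the dihydrobenzofuran core of the target.

**Route**

Step 1
Reactants: 1 6-chlorocoumarin; 2 3,5-dimethoxyphenylboronic acid
Product: 3 (4S)-6-chloro-4-(3,5-dimethoxyphenyl)-3,4-dihydro-2H-chromen-2-one
Conditions: Rh(acac)(C2H4)2 (cat.), (S)-SEGPHOS, excess 2, 1,4-dioxane/H2O 10:1, 60 °C
Reagents that add atoms: none
Why: Hayashi–Miyaura rhodium-catalysed asymmetric 1,4-addition of an arylboronic acid to the coumarin enoate, in which the bisphosphine-bound aryl-rhodium species (monovalent rhodium) should insert the C3=C4 bond from one face so that the ligand antipode fixes C4 as S, while the aryl chloride is inert to this catalyst.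

Step 2
Reactants: 3 (4S)-6-chloro-4-(3,5-dimethoxyphenyl)-3,4-dihydro-2H-chromen-2-one
Product: 5 tert-butyl (3S)-3-[2-(tert-butyldimethylsilyloxy)-5-chlorophenyl]-3-(3,5-dimethoxyphenyl)propanoate, via ring-opened potassium phenoxide 4 (not isolated)
Conditions: KOtBu, THF, −20 to 0 °C; then TBSCl, 0 °C to rt
Reagents that add atoms: potassium tert-butoxide, CC(C)(C)[O-].[K+]; tert-butyldimethylsilyl chloride (TBSCl), CC(C)(C)[Si](C)(C)Cl
Why: Alkoxide transesterification of the aryl-ester lactone is driven by release of the much weaker phenoxide base, the bulky tert-butyl ester does not re-lactonise, and the phenoxide is O-silylated in the same flask; the diaryl-substituted stereocentre has no leaving group next to it and should be untouched.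

Step 3
Reactants: 5 tert-butyl (3S)-3-[2-(tert-butyldimethylsilyloxy)-5-chlorophenyl]-3-(3,5-dimethoxyphenyl)propanoate; 6 4-bromoanisole
Product: 8 tert-butyl (3S)-3-[2-(tert-butyldimethylsilyloxy)-5-chlorophenyl]-3-(3,5-dimethoxyphenyl)-2-(4-methoxyphenyl)propanoate (C2 epimer mixture), via lithium ester enolate 7 (not isolated)
Conditions: LiNCy2, toluene, 0 °C; then 6, Pd(dba)2 (cat.), P(tBu)3, rt
Reagents that add atoms: none
Why: Palladium-catalysed α-arylation of a tert-butyl ester lithium enolate (Buchwald–Hartwig enolate arylation), in which oxidative addition of the zerovalent palladium/P(tBu)3 catalyst into the C–Br bond of 6 at room temperature should be much faster than into the electron-rich C–Cl bond, and the new C2 centre forms as an epimer mixture that is erased later.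

Step 4
Reactants: 8 tert-butyl (3S)-3-[2-(tert-butyldimethylsilyloxy)-5-chlorophenyl]-3-(3,5-dimethoxyphenyl)-2-(4-methoxyphenyl)propanoate
Product: 9 (3S)-3-[2-(tert-butyldimethylsilyloxy)-5-chlorophenyl]-3-(3,5-dimethoxyphenyl)-2-(4-methoxyphenyl)propanoic acid (C2 epimer mixture)
Conditions: TFA, Et3SiH, CH2Cl2, 0 °C
Reagents that add atoms: none
Why: Acidolysis of the tert-butyl ester by alkyl–oxygen cleavage, with triethylsilane reducing the tert-butyl cation before it can alkylate the dimethoxyarene, under brief cold conditions that an aryl silyl ether should tolerate.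

Step 5
Reactants: 9 (3S)-3-[2-(tert-butyldimethylsilyloxy)-5-chlorophenyl]-3-(3,5-dimethoxyphenyl)-2-(4-methoxyphenyl)propanoic acid
Product: 10 1,3-dioxoisoindolin-2-yl (3S)-3-[2-(tert-butyldimethylsilyloxy)-5-chlorophenyl]-3-(3,5-dimethoxyphenyl)-2-(4-methoxyphenyl)propanoate (C2 epimer mixture)
Conditions: N-hydroxyphthalimide, DIC, DMAP (cat.), CH2Cl2, rt
Reagents that add atoms: N-hydroxyphthalimide, O=C1c2ccccc2C(=O)N1O
Why: Carbodiimide (Steglich-type) esterification to the redox-active N-acyloxyphthalimide, which is possible only because the phenol is still silylated and so cannot close the six-membered lactone onto the activated ester.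

Step 6
Reactants: 10 1,3-dioxoisoindolin-2-yl (3S)-3-[2-(tert-butyldimethylsilyloxy)-5-chlorophenyl]-3-(3,5-dimethoxyphenyl)-2-(4-methoxyphenyl)propanoate
Product: 11 (2S,3S)-5-chloro-3-(3,5-dimethoxyphenyl)-2-(4-methoxyphenyl)-2,3-dihydro-1-benzofuran
Conditions: fac-Ir(ppy)3 (cat.), degassed CH2Cl2 (dilute), blue LEDs (450 nm), rt, argon; aqueous work-up
Reagents that add atoms: none
Why: Proposed new method: the photoexcited trivalent iridium complex should transfer one electron to the N-acyloxyphthalimide, which fragments to phthalimide anion, CO2 and the secondary 4-methoxybenzylic radical at the future C2, and the tetravalent iridium left behind should oxidise this electron-rich radical to the 4-methoxybenzylic (quinone-methide-like) cation, closing a redox-neutral cycle. The ortho silyloxy oxygen then adds to the cation in a 5-exo closure that forms O1–C2 and the dihydrofuran ring, and phthalimide anion removes silicon from the resulting silyloxonium ion. The closest known reaction type is the photoredox decarboxylative etherification of benzylic N-acyloxyphthalimides by radical–polar crossover with alcohols, together with the loss of silicon from silyl ethers that capture cations in halo-etherifications; an aryl silyl ether as the internal oxygen nucleophile is the untested element. C2 is made from a planar cation, so the epimer ratio of 10 does not matter, and the 4-methoxyphenyl group should settle trans to the C3 aryl group because closure is reversible up to desilylation and the trans ring avoids eclipsing of the two aryl groups; C3, fixed in step 1, is not involved. The step needs ring closure to outrun loss of the C3 proton (which would give a triarylethene and erase C3) and intermolecular capture by phthalimide nitrogen, and it relies for this on the five-membered proximity of the oxygen, on high dilution, on a non-nucleophilic solvent and on the absence of any base stronger than phthalimide anion.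

Step 7
Reactants: 11 (2S,3S)-5-chloro-3-(3,5-dimethoxyphenyl)-2-(4-methoxyphenyl)-2,3-dihydro-1-benzofuran; 12 3,5-dimethoxystyrene
Product: 13 (2S,3S)-3-(3,5-dimethoxyphenyl)-5-[(E)-2-(3,5-dimethoxyphenyl)ethenyl]-2-(4-methoxyphenyl)-2,3-dihydro-1-benzofuran
Conditions: Pd2(dba)3 (cat.), P(tBu)3, Cy2NMe, 1,4-dioxane, 110 °C
Reagents that add atoms: none
Why: Mizoroki–Heck reaction of an electron-rich aryl chloride, made possible by the bulky electron-rich phosphine on zerovalent palladium, in which syn insertion and syn β-hydride elimination should give the E-stilbene; it is placed after the photochemical step so that the stilbene never meets the photocatalyst.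

Step 8
Reactants: 13 (2S,3S)-3-(3,5-dimethoxyphenyl)-5-[(E)-2-(3,5-dimethoxyphenyl)ethenyl]-2-(4-methoxyphenyl)-2,3-dihydro-1-benzofuran
Product: 14 (2S,3S)-trans-δ-viniferin, 5-[(2S,3S)-5-[(E)-2-(3,5-dihydroxyphenyl)ethenyl]-2-(4-hydroxyphenyl)-2,3-dihydro-1-benzofuran-3-yl]benzene-1,3-diol
Conditions: BBr3 (excess), CH2Cl2, −78 to 0 °C; then H2O
Reagents that add atoms: none
Why: Lewis-acid cleavage of the five aryl methyl ethers by BBr3 (bromide attack at the methyl group of each boron-complexed ether), in which C3 and the alkene geometry are not involved and any reversible ionisation of the O1–C2 bond can only return to the more stable trans ring.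

**Compound list**

1 | 6-chlorocoumarin | O=c1ccc2cc(Cl)ccc2o1 | starting material
2 | 3,5-dimethoxyphenylboronic acid | COc1cc(OC)cc(B(O)O)c1 | starting material
3 | (4S)-6-chloro-4-(3,5-dimethoxyphenyl)-3,4-dihydro-2H-chromen-2-one | O=C1C[C@@H](c2cc(OC)cc(OC)c2)c2cc(Cl)ccc2O1 | intermediate
4 | potassium 4-chloro-2-[(1S)-3-tert-butoxy-1-(3,5-dimethoxyphenyl)-3-oxopropyl]phenolate | CC(C)(C)OC(=O)C[C@@H](c1cc(OC)cc(OC)c1)c1cc(Cl)ccc1[O-].[K+] | intermediate (not isolated)
5 | tert-butyl (3S)-3-[2-(tert-butyldimethylsilyloxy)-5-chlorophenyl]-3-(3,5-dimethoxyphenyl)propanoate | CC(C)(C)OC(=O)C[C@@H](c1cc(OC)cc(OC)c1)c1cc(Cl)ccc1O[Si](C)(C)C(C)(C)C | intermediate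
6 | 4-bromoanisole | COc1ccc(Br)cc1 | starting material
7 | lithium (3S)-1-tert-butoxy-3-[2-(tert-butyldimethylsilyloxy)-5-chlorophenyl]-3-(3,5-dimethoxyphenyl)prop-1-en-1-olate | CC(C)(C)OC([O-])=C[C@@H](c1cc(OC)cc(OC)c1)c1cc(Cl)ccc1O[Si](C)(C)C(C)(C)C.[Li+] | intermediate (not isolated)
8 | tert-butyl (3S)-3-[2-(tert-butyldimethylsilyloxy)-5-chlorophenyl]-3-(3,5-dimethoxyphenyl)-2-(4-methoxyphenyl)propanoate, C2 epimer mixture | CC(C)(C)OC(=O)C(c1ccc(OC)cc1)[C@@H](c1cc(OC)cc(OC)c1)c1cc(Cl)ccc1O[Si](C)(C)C(C)(C)C | intermediate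
9 | (3S)-3-[2-(tert-butyldimethylsilyloxy)-5-chlorophenyl]-3-(3,5-dimethoxyphenyl)-2-(4-methoxyphenyl)propanoic acid, C2 epimer mixture | OC(=O)C(c1ccc(OC)cc1)[C@@H](c1cc(OC)cc(OC)c1)c1cc(Cl)ccc1O[Si](C)(C)C(C)(C)C | intermediate
10 | 1,3-dioxoisoindolin-2-yl (3S)-3-[2-(tert-butyldimethylsilyloxy)-5-chlorophenyl]-3-(3,5-dimethoxyphenyl)-2-(4-methoxyphenyl)propanoate, C2 epimer mixture | O=C(ON1C(=O)c2ccccc2C1=O)C(c1ccc(OC)cc1)[C@@H](c1cc(OC)cc(OC)c1)c1cc(Cl)ccc1O[Si](C)(C)C(C)(C)C | intermediate
11 | (2S,3S)-5-chloro-3-(3,5-dimethoxyphenyl)-2-(4-methoxyphenyl)-2,3-dihydro-1-benzofuran | COc1ccc([C@H]2Oc3ccc(Cl)cc3[C@@H]2c2cc(OC)cc(OC)c2)cc1 | intermediate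
12 | 3,5-dimethoxystyrene | C=Cc1cc(OC)cc(OC)c1 | starting material
13 | (2S,3S)-3-(3,5-dimethoxyphenyl)-5-[(E)-2-(3,5-dimethoxyphenyl)ethenyl]-2-(4-methoxyphenyl)-2,3-dihydro-1-benzofuran | COc1ccc([C@H]2Oc3ccc(/C=C/c4cc(OC)cc(OC)c4)cc3[C@@H]2c2cc(OC)cc(OC)c2)cc1 | intermediate
14 | (2S,3S)-trans-δ-viniferin | Oc1ccc([C@H]2Oc3ccc(/C=C/c4cc(O)cc(O)c4)cc3[C@@H]2c2cc(O)cc(O)c2)cc1 | target

**Step count**

Total steps: 8. Longest linear sequence: 8 steps, from 6-chlorocoumarin.

**Steps most likely to fail, with fallbacks**

Step 6 (proposed new method). What may go wrong: after decarboxylation and oxidation, the cation may lose the C3 proton, suffer a 1,2-aryl shift, or be captured by phthalimide nitrogen faster than the weakly nucleophilic silyl ether oxygen closes the ring. The fallback uses known chemistry, sets out from acid 9 and comes back at 11. Acid 9 is condensed with 1-hydroxypyridine-2(1H)-thione and DIC to the Barton ester, 2-thioxopyridin-1(2H)-yl (3S)-3-[2-(tert-butyldimethylsilyloxy)-5-chlorophenyl]-3-(3,5-dimethoxyphenyl)-2-(4-methoxyphenyl)propanoate F1. Photolysis of this ester under oxygen with tert-butyl thiol, followed by reduction of the hydroperoxide with P(OMe)3 (Barton decarboxylative hydroxylation), should give the nor-alcohol (2S)-2-[2-(tert-butyldimethylsilyloxy)-5-chlorophenyl]-2-(3,5-dimethoxyphenyl)-1-(4-methoxyphenyl)ethan-1-ol F2 as an epimer mixture. TBAF in THF then frees the phenol to give 4-chloro-2-[(1S)-1-(3,5-dimethoxyphenyl)-2-hydroxy-2-(4-methoxyphenyl)ethyl]phenol F3. Catalytic p-toluenesulfonic acid in CH2Cl2 effects the cyclodehydration through the same 4-methoxybenzylic cation, under reversible conditions that favour the trans ring, to give 11.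

Step 3. What may go wrong: coupling at the hindered, strongly basic lithium enolate may stall, which would allow transfer of silicon from the aryl oxygen to the enolate, Claisen-type condensation, or insertion of palladium into the aryl chloride. The fallback sets out from 5 and comes back at 8. Bromination of the silyl ketene acetal of 5 (LiN(SiMe3)2, Me3SiCl, THF, −78 °C; then NBS) should give the α-bromo ester, tert-butyl (3S)-2-bromo-3-[2-(tert-butyldimethylsilyloxy)-5-chlorophenyl]-3-(3,5-dimethoxyphenyl)propanoate F4. Zinc dust in THF converts it into the Reformatsky reagent, the bromozinc enolate of ester 5 F5. This neutral zinc enolate is coupled with an excess of 6 under Pd(dba)2/P(tBu)3 catalysis at room temperature (Negishi-type arylation of a Reformatsky reagent, no lithium amide present) to give 8.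

Step 8. What may go wrong: acid-induced ionisation of the O1–C2 bond and protonation of the electron-rich stilbene may lead to Friedel–Crafts cyclisation or oligomerisation before all five ethers are cleaved. The fallback sets out from 11 and comes back at 14; it moves the ether cleavage in front of the Heck reaction, so that the stilbene never meets BBr3, and ends with a mild transesterification. BBr3 in CH2Cl2 converts 11 into the triphenol 5-[(2S,3S)-5-chloro-2-(4-hydroxyphenyl)-2,3-dihydro-1-benzofuran-3-yl]benzene-1,3-diol F6. Acetic anhydride and pyridine give its triacetate F7. A Heck reaction of F7 with 3,5-diacetoxystyrene (C=Cc1cc(OC(C)=O)cc(OC(C)=O)c1) under the conditions of step 7 should give (2S,3S)-trans-δ-viniferin pentaacetate F8. K2CO3 in methanol at 0 °C under argon then releases 14.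

**Further compounds**

F1 | step 6 | 2-thioxopyridin-1(2H)-yl (3S)-3-[2-(tert-butyldimethylsilyloxy)-5-chlorophenyl]-3-(3,5-dimethoxyphenyl)-2-(4-methoxyphenyl)propanoate (Barton ester, C2 epimers) | O=C(On1ccccc1=S)C(c1ccc(OC)cc1)[C@@H](c1cc(OC)cc(OC)c1)c1cc(Cl)ccc1O[Si](C)(C)C(C)(C)C
F2 | step 6 | (2S)-2-[2-(tert-butyldimethylsilyloxy)-5-chlorophenyl]-2-(3,5-dimethoxyphenyl)-1-(4-methoxyphenyl)ethan-1-ol (C1 epimers) | COc1ccc(C(O)[C@@H](c2cc(OC)cc(OC)c2)c2cc(Cl)ccc2O[Si](C)(C)C(C)(C)C)cc1
F3 | step 6 | 4-chloro-2-[(1S)-1-(3,5-dimethoxyphenyl)-2-hydroxy-2-(4-methoxyphenyl)ethyl]phenol (carbinol epimers) | COc1ccc(C(O)[C@@H](c2cc(OC)cc(OC)c2)c2cc(Cl)ccc2O)cc1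
F4 | step 3 | tert-butyl (3S)-2-bromo-3-[2-(tert-butyldimethylsilyloxy)-5-chlorophenyl]-3-(3,5-dimethoxyphenyl)propanoate (C2 epimers) | CC(C)(C)OC(=O)C(Br)[C@@H](c1cc(OC)cc(OC)c1)c1cc(Cl)ccc1O[Si](C)(C)C(C)(C)C
F5 | step 3 | bromozinc enolate of tert-butyl (3S)-3-[2-(tert-butyldimethylsilyloxy)-5-chlorophenyl]-3-(3,5-dimethoxyphenyl)propanoate (Reformatsky reagent) | CC(C)(C)OC(O[Zn]Br)=C[C@@H](c1cc(OC)cc(OC)c1)c1cc(Cl)ccc1O[Si](C)(C)C(C)(C)C
F6 | step 8 | 5-[(2S,3S)-5-chloro-2-(4-hydroxyphenyl)-2,3-dihydro-1-benzofuran-3-yl]benzene-1,3-diol | Oc1ccc([C@H]2Oc3ccc(Cl)cc3[C@@H]2c2cc(O)cc(O)c2)cc1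
F7 | step 8 | triacetate of F6, 5-[(2S,3S)-2-(4-acetoxyphenyl)-5-chloro-2,3-dihydro-1-benzofuran-3-yl]-1,3-phenylene diacetate | CC(=O)Oc1ccc([C@H]2Oc3ccc(Cl)cc3[C@@H]2c2cc(OC(C)=O)cc(OC(C)=O)c2)cc1
F8 | step 8 | (2S,3S)-trans-δ-viniferin pentaacetate | CC(=O)Oc1ccc([C@H]2Oc3ccc(/C=C/c4cc(OC(C)=O)cc(OC(C)=O)c4)cc3[C@@H]2c2cc(OC(C)=O)cc(OC(C)=O)c2)cc1
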